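**Retrosynthetic overview**
1. Target 9 ⇒ ynone 8 by cutting the pyranone O1–C2 bond. This C–O ring closure (demethylative 6-endo-dig cyclisation) is the key step and the only ring formed; rings A and B are bought.
2. Ynone 8 ⇒ phenol 4 + arylpropiolic acid 5, by Friedel–Crafts acylation at the only free ring carbon of 4.
3. Phenol 4 ⇒ 1,2,4,5-tetramethoxybenzene 1, by C–H → C–O (lithiation, borylation, oxidation).
4. Compounds 1 and 4 and ring A of 8 are mirror-symmetric, so no regiochemical choice arises in any step.

Assumption: the target has no stereogenic element (it is achiral, so no stereocontrol is needed), and 3-(3,4-dimethoxyphenyl)propiolic acid is taken as a catalogue compound.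

**Step 1**
Reactants: 1 1,2,4,5-tetramethoxybenzene
Product: 4 2,3,5,6-tetramethoxyphenol, via aryllithium 2 (not isolated), via lithium arylborate 3 (not isolated)
Conditions: n-BuLi (1.05 equiv), TMEDA, THF, 0 °C → rt; B(OMe)3, −78 °C → rt; AcOH then 30% H2O2, 0 °C → rt; Na2S2O3 quench
Reagents that add atoms: n-butyllithium [Li]CCCC (Li of 2); trimethyl borate COB(OC)OC (B(OMe)3 of 3); hydrogen peroxide OO (the new O of 4)
Why: Directed ortho-metalation followed by borylation and oxidation: both ring C–H bonds of 1 are equivalent and each is flanked by two coordinating OMe groups, so one equivalent of n-BuLi gives a single aryllithium, and the peroxide-induced 1,2-aryl shift from boron to oxygen forms the future C7–O bond; no stereocenter arises.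

**Step 2**
Reactants: 4 2,3,5,6-tetramethoxyphenol; 5 3-(3,4-dimethoxyphenyl)prop-2-ynoic acid
Product: 8 3-(3,4-dimethoxyphenyl)-1-(4-hydroxy-2,3,5,6-tetramethoxyphenyl)prop-2-yn-1-one, via acid chloride 6 (not isolated), via aluminium phenoxide 7 (not isolated)
Conditions: (i) 5, (COCl)2, cat. DMF, CH2Cl2, 0 °C → rt, evaporate; (ii) 4, Me2AlCl (2.2 equiv), CH2Cl2, −78 °C, then 6, −78 → −30 °C; 1 M HCl
Reagents that add atoms: oxalyl chloride ClC(=O)C(=O)Cl (Cl of 6); dimethylaluminium chloride C[Al](C)Cl (Al, CH3 and Cl of 7; none of these atoms remain in 8)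
Why: Friedel–Crafts acylation: Me2AlCl converts the phenol into an aluminium phenoxide (methane is lost), which blocks O-acylation and makes the single free ring carbon (para to O–Al) strongly nucleophilic toward the Al-activated alkynoyl chloride, while the remaining Al–CH3 bonds consume the HCl formed so that it cannot add to the ynone; no stereocenter arises.

**Step 3**
Reactants: 8 3-(3,4-dimethoxyphenyl)-1-(4-hydroxy-2,3,5,6-tetramethoxyphenyl)prop-2-yn-1-one
Product: 9 2-(3,4-dimethoxyphenyl)-7-hydroxy-5,6,8-trimethoxy-4H-chromen-4-one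
Conditions: IPrAuNTf2 (5 mol %), AcOH (10 equiv), dry DCE, 60 °C
Reagents that add atoms: none
Why: Proposed new method: gold(I)-catalysed demethylative 6-endo-dig oxa-cyclisation, in which the cationic NHC–Au(I) π-activates the ynone, either of the two symmetry-equivalent ortho-OMe oxygens adds to the β-alkyne carbon (the Michael terminus, its cationic character stabilised by the 3,4-dimethoxyphenyl group, so 6-endo beats 5-exo), the resulting aryl(methyl)oxonium passes its CH3 to acetic acid (methyl acetate), and the proton released protodeaurates C3 to turn the catalyst over and give the C3–H flavone with its peri 5-OMe untouched because no halide or oxophilic Lewis acid is present; the closest known reaction types are the ICl-induced demethylative iodocyclisation of o-methoxyaryl ynones to 3-iodochromones and the Au-catalysed cyclisation of o-(allyloxy/benzyloxy)aryl ynones in which the O-substituent migrates to C3; no stereocenter arises.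

**Compound list**
1 | 1,2,4,5-tetramethoxybenzene | COc1cc(OC)c(OC)cc1OC | starting material
2 | (2,3,5,6-tetramethoxyphenyl)lithium | [Li]c1c(OC)c(OC)cc(OC)c1OC | intermediate
3 | lithium trimethoxy(2,3,5,6-tetramethoxyphenyl)borate | [Li+].CO[B-](OC)(OC)c1c(OC)c(OC)cc(OC)c1OC | intermediate
4 | 2,3,5,6-tetramethoxyphenol | COc1cc(OC)c(OC)c(O)c1OC | intermediate
5 | 3-(3,4-dimethoxyphenyl)prop-2-ynoic acid | COc1ccc(C#CC(=O)O)cc1OC | starting material
6 | 3-(3,4-dimethoxyphenyl)prop-2-ynoyl chloride | COc1ccc(C#CC(=O)Cl)cc1OC | intermediate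
7 | chloro(methyl)aluminium 2,3,5,6-tetramethoxyphenoxide | COc1cc(OC)c(OC)c(O[Al](C)Cl)c1OC | intermediate
8 | 3-(3,4-dimethoxyphenyl)-1-(4-hydroxy-2,3,5,6-tetramethoxyphenyl)prop-2-yn-1-one | COc1ccc(C#CC(=O)c2c(OC)c(OC)c(O)c(OC)c2OC)cc1OC | intermediate
9 | 2-(3,4-dimethoxyphenyl)-7-hydroxy-5,6,8-trimethoxy-4H-chromen-4-one (7-hydroxy-3',4',5,6,8-pentamethoxyflavone) | COc1ccc(-c2cc(=O)c3c(OC)c(OC)c(O)c(OC)c3o2)cc1OC | target

**Step count and risks**
Total steps: 3. Longest linear sequence: 3 (1 → 4 → 8 → 9); acid 5 enters in step 2.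

Steps most likely to fail, most risky first:

Step 3 (the proposed new cyclisation). Methyl transfer from the oxonium to acetic acid may be slow, so the ring closure reverts. Gold-catalysed hydration of the ynone or intermolecular O-methylation of the free phenol could also compete. The fallback uses known chemistry and sets out from 8. ICl (1.5 equiv) in CH2Cl2 at −78 °C effects the established demethylative iodocyclisation to 2-(3,4-dimethoxyphenyl)-7-hydroxy-3-iodo-5,6,8-trimethoxy-4H-chromen-4-one F1. Hydrodeiodination of this compound with Pd/C and HCO2Na in DMF at 60 °C then returns to the route at 9.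

Step 2. An unprotected, very electron-rich phenol and an alkynoyl chloride can give O-acylation, chloride addition to the ynone or chelation-driven demethylation. The fallback abandons the ynone, sets out from 4 and comes back at 9, bypassing 8. Phenol 4 is acylated with purchased (E)-3,4-dimethoxycinnamoyl chloride and AlCl3 (3.5 equiv) in CH2Cl2 at 0 °C → rt. This gives (E)-3-(3,4-dimethoxyphenyl)-1-(4-hydroxy-2,3,5,6-tetramethoxyphenyl)prop-2-en-1-one F2, which is not isolated because the aluminium chelate cleaves one of its two equivalent ortho-OMe groups in the same pot. The product is (E)-1-(2,4-dihydroxy-3,5,6-trimethoxyphenyl)-3-(3,4-dimethoxyphenyl)prop-2-en-1-one F3. Oxidative cyclisation of this 2'-hydroxychalcone with catalytic I2 in DMSO at 120 °C gives 9.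

Step 1. The phenol 4 is easily over-oxidised, and lithiation may be incomplete or double. The fallback sets out from 1 and comes back at 4. Electrophilic bromination with NBS (1.0 equiv) in MeCN at 0 °C gives 3-bromo-1,2,4,5-tetramethoxybenzene F4. Pd-catalysed hydroxylation of this bromide (Pd2(dba)3, tBuXPhos, KOH, dioxane/H2O, 100 °C, then acid work-up) gives 4.

**Further compounds**
F1 | step 3 | 2-(3,4-dimethoxyphenyl)-7-hydroxy-3-iodo-5,6,8-trimethoxy-4H-chromen-4-one | COc1ccc(-c2oc3c(OC)c(O)c(OC)c(OC)c3c(=O)c2I)cc1OC
F2 | step 2 | (E)-3-(3,4-dimethoxyphenyl)-1-(4-hydroxy-2,3,5,6-tetramethoxyphenyl)prop-2-en-1-one | COc1ccc(/C=C/C(=O)c2c(OC)c(OC)c(O)c(OC)c2OC)cc1OC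
F3 | step 2 | (E)-1-(2,4-dihydroxy-3,5,6-trimethoxyphenyl)-3-(3,4-dimethoxyphenyl)prop-2-en-1-one | COc1ccc(/C=C/C(=O)c2c(O)c(OC)c(O)c(OC)c2OC)cc1OC
F4 | step 1 | 3-bromo-1,2,4,5-tetramethoxybenzene | COc1cc(OC)c(OC)c(Br)c1OC
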